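The ten-membered carbocycle is closed at C5–C6 (germacrane numbering), the bond joining the vinylic CH of the (Z)-C4=C5 alkene to the oxygen-bearing γ-carbon that the carbocycle shares with the butenolide. An intramolecular Nozaki–Hiyama–Kishi reaction unites two electrophilic carbons: a (Z)-vinyl iodide (C5) and an aldehyde (C6) that sits cis to a methyl ester on the tetrasubstituted C7=C11 alkene. The resulting C6 alkoxide lactonises at once, so one operation gives the macrocycle, the C6 stereocentre and the butenolide. In the precursor the C1/C9 aldol is masked as a 2-isoxazoline, made by a hydroxyl-directed nitrile oxide cycloaddition that sets C9 and C10 from C8; the formyl acrylate comes from a 3,4-disubstituted furan.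

Key step: step 12

Numbering used: C1 ketone carbon, C2 and C3 ring CH2, C4=C5 ring alkene (C15 methyl on C4), C6 lactone O–CH, C7=C11 butenolide alkene, C12 lactone carbonyl, C13 acetoxymethyl carbon, C8 methacrylate-bearing carbon, C9 carbinol carbon, C10 methyl-bearing carbon (C14 its methyl).

Remark: furan-3,4-diyldimethanol, propyne, acetaldoxime, prop-2-yn-1-ol and dicyclohexylborane are taken as stock materials; the lactol 20 and the endoperoxide 19 are epimer mixtures at centres that are planarised or created later.

**Step 1**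
Reactants: 1 prop-2-yn-1-ol
Product: 2 (Z)-3-iodo-2-methylprop-2-en-1-ol
Conditions: MeMgBr (2.5 equiv), CuI (10 mol %), Et2O/THF, −10 °C to rt; then I2, THF, −78 to 0 °C
Reagents that add atoms: methylmagnesium bromide C[Mg]Br; iodine II
Why: Copper-catalysed anti-carbomagnesiation of the propargylic alkoxide gives a five-membered alkenylmagnesium chelate with Mg cis to CH2O, so iodinolysis with retention should give the Z iodide that becomes C3–C4(C15)=C5.

**Step 2**
Reactants: 2 (Z)-3-iodo-2-methylprop-2-en-1-ol
Product: 3 (Z)-3-bromo-1-iodo-2-methylprop-1-ene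
Conditions: CBr4, PPh3, CH2Cl2, 0 °C
Reagents that add atoms: tetrabromomethane BrC(Br)(Br)Br
Why: Appel bromination of the primary allylic alcohol proceeds by SN2 displacement and leaves the alkene geometry untouched.

**Step 3**
Reactants: 3 (Z)-3-bromo-1-iodo-2-methylprop-1-ene; 4 acetaldoxime
Product: 5 (Z)-5-iodo-4-methylpent-4-enal oxime
Conditions: 4, n-BuLi (2.05 equiv), THF, −78 to 0 °C; then 3, −78 °C to rt; H2O
Reagents that add atoms: none
Why: Alkylation of the oxime C,O-dianion at carbon by the reactive allylic bromide (SN2) should join C2 to C3 and deliver the nitrile oxide precursor directly.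

**Step 4**
Reactants: 6 furan-3,4-diyldimethanol
Product: 7 [4-(tert-butyldimethylsilyloxymethyl)furan-3-yl]methanol
Conditions: NaH (1.0 equiv), THF, 0 °C; then TBSCl (1.0 equiv), rt
Reagents that add atoms: tert-butyldimethylsilyl chloride CC(C)(C)[Si](C)(C)Cl
Why: Silylation of the sparingly soluble monosodium alkoxide of a symmetrical diol is the standard monoprotection (silyl ether formation).

**Step 5**
Reactants: 7 [4-(tert-butyldimethylsilyloxymethyl)furan-3-yl]methanol
Product: 8 4-(tert-butyldimethylsilyloxymethyl)furan-3-carbaldehyde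
Conditions: MnO2 (excess), CH2Cl2, rt
Reagents that add atoms: none
Why: MnO2 oxidation of the furylic (benzylic-type) alcohol should stop cleanly at the aldehyde, which becomes C8.

**Step 6**
Reactants: 8 4-(tert-butyldimethylsilyloxymethyl)furan-3-carbaldehyde; 9 propyne
Product: 12 (S,E)-1-[4-(tert-butyldimethylsilyloxymethyl)furan-3-yl]but-2-en-1-ol, via alkenylborane 10 (not isolated), via alkenylzinc 11 (not isolated)
Conditions: 9, dicyclohexylborane, toluene, 0 °C; Et2Zn, −78 °C; (−)-3-exo-morpholinoisoborneol (4 mol %), then 8, −10 °C; aq. NH4Cl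
Reagents that add atoms: none
Why: syn-Hydroboration of propyne, boron-to-zinc transmetalation and amino-alcohol-catalysed asymmetric alkenylzinc addition should deliver the E-propenyl group to the Si face of the aldehyde, setting C8 by catalyst control (the antipodal ligand is used should the sense prove opposite).

**Step 7**
Reactants: 5 (Z)-5-iodo-4-methylpent-4-enal oxime; 12 (S,E)-1-[4-(tert-butyldimethylsilyloxymethyl)furan-3-yl]but-2-en-1-ol
Product: 15 (R)-[4-(tert-butyldimethylsilyloxymethyl)furan-3-yl][(4R,5R)-3-((Z)-4-iodo-3-methylbut-3-enyl)-4-methyl-4,5-dihydroisoxazol-5-yl]methanol, via hydroximoyl chloride 13 (not isolated), via nitrile oxide 14 (not isolated)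
Conditions: 5, t-BuOCl, CH2Cl2, −78 °C; then 12, i-PrOH, EtMgBr, CH2Cl2, 0 °C to rt
Reagents that add atoms: none
Why: In this magnesium-alkoxide-directed nitrile oxide 1,3-dipolar cycloaddition, magnesium binds both partners and delivers the dipole oxygen to C9 on the face syn to the C8 oxygen (C8–H in the alkene plane), while suprafacial addition to the E-alkene places the C10 methyl trans to C9, so C9 and C10 are set from C8 by substrate control.

**Step 8**
Reactants: 15 isoxazolinyl furyl carbinol
Product: 16 (R)-[4-(tert-butyldimethylsilyloxymethyl)furan-3-yl][(4R,5R)-3-((Z)-4-iodo-3-methylbut-3-enyl)-4-methyl-4,5-dihydroisoxazol-5-yl]methyl 2-methylprop-2-enoate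
Conditions: methacrylic anhydride, Et3N, DMAP (cat.), CH2Cl2, 0 °C to rt
Reagents that add atoms: methacrylic anhydride C=C(C)C(=O)OC(=O)C(C)=C
Why: DMAP-catalysed acylation of the only free hydroxyl puts the methacrylate on C8 while the C9 oxygen is locked in the isoxazoline, so no diol differentiation or acyl migration arises.

**Step 9**
Reactants: 16 silyl ether methacrylate
Product: 18 (R)-[4-(acetoxymethyl)furan-3-yl][(4R,5R)-3-((Z)-4-iodo-3-methylbut-3-enyl)-4-methyl-4,5-dihydroisoxazol-5-yl]methyl 2-methylprop-2-enoate, via primary alcohol 17 (not isolated)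
Conditions: HF·pyridine, pyridine/THF, 0 °C to rt; then Ac2O, DMAP (cat.), 0 °C
Reagents that add atoms: acetic anhydride CC(=O)OC(C)=O
Why: Buffered fluoride desilylation followed in the same flask by pyridine/DMAP acetylation converts the primary silyl ether into the C13 acetate without giving the methacrylate time to migrate.

**Step 10**
Reactants: 18 furan acetate methacrylate
Product: 20 (R)-[4-(acetoxymethyl)-2-hydroxy-5-oxo-2,5-dihydrofuran-3-yl][(4R,5R)-3-((Z)-4-iodo-3-methylbut-3-enyl)-4-methyl-4,5-dihydroisoxazol-5-yl]methyl 2-methylprop-2-enoate (lactol epimers), via furan endoperoxide 19 (not isolated)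
Conditions: O2, hν (visible), tetraphenylporphyrin (cat.), i-Pr2NEt, CH2Cl2, −78 °C to rt
Reagents that add atoms: dioxygen (as singlet oxygen) O=O
Why: [4+2] cycloaddition of singlet oxygen to the furan is followed by Kornblum–DeLaMare fragmentation, in which the hindered amine removes the less encumbered bridgehead hydrogen (next to the acetoxymethyl-bearing C11), so that carbon becomes the C12 carbonyl and the carbon next to C7 becomes the C6 lactol.

**Step 11**
Reactants: 20 hydroxybutenolide
Product: 21 methyl (2Z,4R)-2-(acetoxymethyl)-3-formyl-4-(2-methylprop-2-enoyloxy)-4-[(4R,5R)-3-((Z)-4-iodo-3-methylbut-3-enyl)-4-methyl-4,5-dihydroisoxazol-5-yl]but-2-enoate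
Conditions: TMSCHN2, MeOH/toluene, 0 °C; AcOH quench
Reagents that add atoms: trimethylsilyldiazomethane C[Si](C)(C)C=[N+]=[N-]
Why: Diazoalkane O-methylation of the ring-opened carboxylic acid tautomer of the pseudo-acid traps the open (Z)-formyl ester, erasing the lactol epimers; the tetrasubstituted alkene cannot isomerise.

**Step 12**
Reactants: 21 (Z)-formyl acrylate vinyl iodide
Product: 23 isoxazoline-bridged macrocyclic butenolide (6R,8R; C1=N–O–C9 isoxazoline, 4Z), via macrocyclic hydroxy ester 22 (not isolated)
Conditions: CrCl2 (10 equiv), NiCl2 (0.2 equiv), DMSO, rt, slow addition to 2 mM; aq. NH4Cl; then silica gel or pyridinium p-toluenesulfonate (cat.), CH2Cl2 if lactonisation is incomplete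
Reagents that add atoms: none
Why: Zerovalent nickel inserts into the C5–I bond, transmetalation gives a (Z)-alkenyl trivalent chromium species with retained geometry that adds to the C6 aldehyde, and the chromium alkoxide then acylates onto the cis C12 methyl ester with loss of methoxide. The closest known type is an intramolecular Nozaki–Hiyama–Kishi macrocyclisation with in situ lactonisation, a reductive union of two electrophilic carbons. The ten-membered carbocycle closes by 10-exo-trig attack on the carbonyl and the butenolide by 5-exo-trig acyl substitution. For C6, allylic 1,3-strain between C8 and C13 should hold C8–H in the plane of C7=C11 and put C9 with its tether on one face, so the s-trans enal is attacked on its Re face from that side to give 6R; a chiral sulfonamide ligand on chromium can reinforce this. The step needs aldehyde-only chemoselectivity and no competing closure: the isoxazoline hides the C1 ketone, which C5 would otherwise attack in a five-membered closure, and the C9 hydroxyl, which would otherwise acetalise C6. The Z geometry of the iodide and high dilution favour ring closure over oligomerisation.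

**Step 13**
Reactants: 23 isoxazoline-bridged macrocyclic butenolide
Product: 25 CNP0164859.1 (6R,8R,9R,10S; 4Z), via hydroxy imine 24 (not isolated)
Conditions: Mo(CO)6, MeCN/H2O, 80 °C
Reagents that add atoms: water O
Why: Mo(CO)6-mediated reductive N–O cleavage of the 2-isoxazoline gives the β-hydroxy imine, which hydrolyses in the aqueous medium to the C1 ketone and C9 alcohol without touching esters, alkenes or the C9/C10 stereocentres.

**Compound list**
1 | prop-2-yn-1-ol | C#CCO | starting material
2 | (Z)-3-iodo-2-methylprop-2-en-1-ol | OC/C(C)=C\I | intermediate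
3 | (Z)-3-bromo-1-iodo-2-methylprop-1-ene | BrC/C(C)=C\I | intermediate
4 | acetaldoxime | CC=NO | starting material
5 | (Z)-5-iodo-4-methylpent-4-enal oxime | ON=CCC/C(C)=C\I | intermediate
6 | furan-3,4-diyldimethanol | OCc1cocc1CO | starting material
7 | [4-(tert-butyldimethylsilyloxymethyl)furan-3-yl]methanol | OCc1cocc1CO[Si](C)(C)C(C)(C)C | intermediate
8 | 4-(tert-butyldimethylsilyloxymethyl)furan-3-carbaldehyde | O=Cc1cocc1CO[Si](C)(C)C(C)(C)C | intermediate
9 | propyne | CC#C | starting material
10 | dicyclohexyl[(E)-prop-1-enyl]borane | C/C=C/B(C1CCCCC1)C1CCCCC1 | intermediate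
11 | ethyl[(E)-prop-1-enyl]zinc | C/C=C/[Zn]CC | intermediate
12 | (S,E)-1-[4-(tert-butyldimethylsilyloxymethyl)furan-3-yl]but-2-en-1-ol | C/C=C/[C@H](O)c1cocc1CO[Si](C)(C)C(C)(C)C | intermediate
13 | (Z)-N-hydroxy-5-iodo-4-methylpent-4-enimidoyl chloride | ON=C(Cl)CC/C(C)=C\I | intermediate
14 | (Z)-5-iodo-4-methylpent-4-enenitrile oxide | [O-][N+]#CCC/C(C)=C\I | intermediate
15 | (R)-[4-(tert-butyldimethylsilyloxymethyl)furan-3-yl][(4R,5R)-3-((Z)-4-iodo-3-methylbut-3-enyl)-4-methyl-4,5-dihydroisoxazol-5-yl]methanol | I/C=C(C)\CCC1=NO[C@@H]([C@H](O)c2cocc2CO[Si](C)(C)C(C)(C)C)[C@@H]1C | intermediate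
16 | methacrylate ester of 15 | I/C=C(C)\CCC1=NO[C@@H]([C@H](OC(=O)C(C)=C)c2cocc2CO[Si](C)(C)C(C)(C)C)[C@@H]1C | intermediate
17 | (R)-[4-(hydroxymethyl)furan-3-yl][(4R,5R)-isoxazolinyl]methyl 2-methylprop-2-enoate | I/C=C(C)\CCC1=NO[C@@H]([C@H](OC(=O)C(C)=C)c2cocc2CO)[C@@H]1C | intermediate
18 | (R)-[4-(acetoxymethyl)furan-3-yl][(4R,5R)-isoxazolinyl]methyl 2-methylprop-2-enoate | I/C=C(C)\CCC1=NO[C@@H]([C@H](OC(=O)C(C)=C)c2cocc2COC(C)=O)[C@@H]1C | intermediate
19 | 2,5-endoperoxide of the furan ring of 18 (2,3,7-trioxabicyclo[2.2.1]hept-5-ene) | I/C=C(C)\CCC1=NO[C@@H]([C@H](OC(=O)C(C)=C)C2=C(COC(C)=O)C3OOC2O3)[C@@H]1C | intermediate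
20 | (R)-[4-(acetoxymethyl)-2-hydroxy-5-oxo-2,5-dihydrofuran-3-yl][(4R,5R)-isoxazolinyl]methyl 2-methylprop-2-enoate, lactol epimers | I/C=C(C)\CCC1=NO[C@@H]([C@H](OC(=O)C(C)=C)C2=C(COC(C)=O)C(=O)OC2O)[C@@H]1C | intermediate
21 | methyl (2Z,4R)-2-(acetoxymethyl)-3-formyl-4-(2-methylprop-2-enoyloxy)-4-[(4R,5R)-isoxazolinyl]but-2-enoate | I/C=C(C)\CCC1=NO[C@@H]([C@H](OC(=O)C(C)=C)/C(C=O)=C(\COC(C)=O)C(=O)OC)[C@@H]1C | intermediate
22 | macrocyclic (6R)-hydroxy methyl ester (C5–C6 bond formed, C12 ester cis to C6, isoxazoline retained) | C=C(C)C(=O)O[C@@H]1/C(=C(\COC(C)=O)C(=O)OC)[C@H](O)/C=C(/C)CCC2=NO[C@@H]1[C@@H]2C | intermediate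
23 | isoxazoline-bridged macrocyclic butenolide (target with C1=N–O–C9 in place of C1=O and C9–OH) | C=C(C)C(=O)O[C@@H]1C2=C(COC(C)=O)C(=O)O[C@@H]2/C=C(/C)CCC3=NO[C@@H]1[C@@H]3C | intermediate
24 | C1 imine of the target (β-hydroxy ketimine) | C=C(C)C(=O)O[C@@H]1C2=C(COC(C)=O)C(=O)O[C@@H]2/C=C(/C)CCC(=N)[C@@H](C)[C@H]1O | intermediate
25 | CNP0164859.1, (4Z,6R,8R,9R,10S)-13-acetoxy-9-hydroxy-8-(2-methylprop-2-enoyloxy)-1-oxogermacra-4,7(11)-dien-12,6-olide | C=C(C)C(=O)O[C@@H]1C2=C(COC(C)=O)C(=O)O[C@@H]2/C=C(/C)CCC(=O)[C@@H](C)[C@H]1O | target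

**Totals**
Total step count: 13. Longest linear sequence: 10 steps (steps 1–3 or 4–6, then 7–13).

**Steps most likely to fail**

Step 12. The bridged ten-membered ring may close slowly, so that oligomerisation, reduction of the electron-poor formyl acrylate or of the N–O bond by divalent chromium, or attack on the wrong aldehyde face takes over. The fallback sets out from 20: acetylation of the lactol (Ac2O, pyridine) should give the 5-acetoxybutenolide F1 as an epimer mixture. A nickel-catalysed reductive cross-electrophile macrocyclisation (NiBr2(MeOCH2CH2OMe), 4,4′-di-tert-butyl-2,2′-bipyridine, zinc dust, N,N-dimethylacetamide, high dilution) would then couple the vinyl iodide with the nickel π-allyl formed by ionisation of the C6 acetate. Both C6 epimers converge through that planar allyl, and bond formation at the less substituted C6 terminus returns to 23.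

Step 10. Proton loss from the wrong bridgehead of the endoperoxide would give the regioisomeric hydroxybutenolide. The fallback sets out from 18: dimethyldioxirane (acetone, −78 °C) should open the furan to the (Z)-enedial F2. Pinnick oxidation (NaClO2, NaH2PO4, 2-methyl-2-butene, t-BuOH/H2O) should then oxidise the less hindered C12 aldehyde, and the acid formed closes onto the C6 aldehyde, protecting it and returning to 20.

Step 7. Allylic strain is weak on the E-alkene, so facial selectivity may be poor, and incomplete magnesium chelation would erode regioselectivity. The fallback sets out from 5 (chlorinated to 13 as before) and moves stereocontrol to a reagent. A zinc-bridged, tartrate-controlled asymmetric nitrile oxide cycloaddition to (E)-but-2-en-1-ol (Et2Zn, the diisopropyl tartrate enantiomer giving the 4R,5R adduct) should give the isoxazolinylmethanol F3. Parikh–Doering oxidation (SO3·pyridine, DMSO, i-Pr2NEt) gives the isoxazoline-5-carbaldehyde F4. Silylation of purchasable (4-bromofuran-3-yl)methanol gives the silyl ether F5, and bromine–lithium exchange (n-BuLi, −78 °C) gives the furyllithium F6. Chelation-controlled addition of F6 to F4 precomplexed with MgBr2·OEt2 (magnesium bridging the aldehyde and ring oxygens) should give the syn carbinol, returning to 15.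

**Further compounds**
F1 | step 12 | (R)-[2-acetoxy-4-(acetoxymethyl)-5-oxo-2,5-dihydrofuran-3-yl][(4R,5R)-3-((Z)-4-iodo-3-methylbut-3-enyl)-4-methyl-4,5-dihydroisoxazol-5-yl]methyl 2-methylprop-2-enoate (epimers at the acetal carbon) | I/C=C(C)\CCC1=NO[C@@H]([C@H](OC(=O)C(C)=C)C2=C(COC(C)=O)C(=O)OC2OC(C)=O)[C@@H]1C
F2 | step 10 | (R,Z)-3-(acetoxymethyl)-2-formyl-1-[(4R,5R)-3-((Z)-4-iodo-3-methylbut-3-enyl)-4-methyl-4,5-dihydroisoxazol-5-yl]-4-oxobut-2-enyl 2-methylprop-2-enoate | I/C=C(C)\CCC1=NO[C@@H]([C@H](OC(=O)C(C)=C)/C(C=O)=C(\COC(C)=O)C=O)[C@@H]1C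
F3 | step 7 | [(4R,5R)-3-((Z)-4-iodo-3-methylbut-3-enyl)-4-methyl-4,5-dihydroisoxazol-5-yl]methanol | I/C=C(C)\CCC1=NO[C@@H](CO)[C@@H]1C
F4 | step 7 | (4R,5R)-3-((Z)-4-iodo-3-methylbut-3-enyl)-4-methyl-4,5-dihydroisoxazole-5-carbaldehyde | I/C=C(C)\CCC1=NO[C@@H](C=O)[C@@H]1C
F5 | step 7 | [(4-bromofuran-3-yl)methoxy](tert-butyl)dimethylsilane | Brc1cocc1CO[Si](C)(C)C(C)(C)C
F6 | step 7 | [4-(tert-butyldimethylsilyloxymethyl)furan-3-yl]lithium | [Li]c1cocc1CO[Si](C)(C)C(C)(C)C
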